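**Retrosynthetic overview**
- The target is reached from its C15 diethyl acetal; the angelate (O6) and methacrylate (O9) are put on late, each at a stage where only that hydroxyl is free.
- The α-methylene-γ-lactone comes from a C7 acrylic acid that displaces an 8β-mesylate with inversion, and the 9β-alcohol from a C9 ketone (bulky hydride).
- Key disconnection: C10–C1, made by an intermolecular aldol of a ring enolate with acetaldehyde; the enolate arises by cuprate 1,4-addition of the C4/C3/C15 unit to a 6,8-dioxygenated enone, and the aldol product is dehydrated to the vinyl group.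
- That enone comes from (S)-carvone by side-chain chlorination/hydroxylation, Rubottom oxidation (O6), epoxidation/Wharton transposition/oxidation and a second Rubottom oxidation (O8).
- Ring order: the cyclohexane is carvone's own ring (chiral pool); the γ-lactone is the only ring made, closed in step 17.

Assumption and convention: 2-bromo-3,3-diethoxyprop-1-ene is taken as a catalogue reagent; from the Wharton product on, elemane numbering is used (ring C5–C10; C10 carries methyl C14 and vinyl C1=C2; C5 carries C4(=C3)–C15; C7 carries C11(=C13)–C12), β is the face of the C14 methyl and α the opposite face; earlier compounds keep carvone numbering.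

**Route**

Step 1
Reactants: 1 (S)-(+)-carvone
Product: 2 (S)-10-chlorocarvone
Conditions: Ca(OCl)2, CO2 (dry ice), CH2Cl2/H2O, 0 °C
Reagents that add atoms: calcium hypochlorite Ca(OCl)2, [Ca+2].[O-]Cl.[O-]Cl
Why: Ene-type allylic chlorination by HOCl made in situ (Wolinsky chlorination) attacks only the electron-rich 1,1-disubstituted alkene, so the enone and the C5 stereocentre are untouched.

Step 2
Reactants: 2 (S)-10-chlorocarvone
Product: 4 (S)-10-hydroxycarvone, via 10-acetoxycarvone 3 (not isolated)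
Conditions: KOAc, NaI (cat.), DMF, 60 °C; then K2CO3 (0.2 equiv), MeOH, 0 °C
Reagents that add atoms: potassium acetate KOAc, CC(=O)[O-].[K+]
Why: SN2 displacement of the primary allylic chloride by acetate and K2CO3-catalysed transesterification free the alcohol without touching the enone; no stereocentre is involved.

Step 3
Reactants: 4 (S)-10-hydroxycarvone
Product: 5 bis-silyl dienol ether
Conditions: LiN(iPr)2 (2.3 equiv), THF, −78 °C; t-BuMe2SiCl (2.5 equiv), DMPU, −78 → 0 °C
Reagents that add atoms: tert-butyldimethylsilyl chloride, CC(C)(C)[Si](C)(C)Cl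
Why: Kinetic α′-deprotonation (C6) of the enone alkoxide and O-silylation of both oxygens give the cross-conjugated silyl dienol ether (silyl enol ether formation) and protect the primary alcohol in the same operation.

Step 4
Reactants: 5 bis-silyl dienol ether
Product: 6 5,6-trans α-silyloxy enone
Conditions: mCPBA (1.05 equiv), NaHCO3, CH2Cl2, −20 → 0 °C
Reagents that add atoms: mCPBA, OOC(=O)c1cccc(Cl)c1
Why: Rubottom oxidation: the peracid epoxidises the enol ether anti to the adjacent C5 side chain and a 1,4-silyl shift gives the 5,6-trans α-silyloxy ketone, which is also the more stable diequatorial epimer.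

Step 5
Reactants: 6 5,6-trans α-silyloxy enone
Product: 7 epoxy ketone
Conditions: t-BuOOH, benzyltrimethylammonium hydroxide (cat.), THF, 0 °C
Reagents that add atoms: tert-butyl hydroperoxide, CC(C)(C)OO
Why: Weitz–Scheffer nucleophilic epoxidation occurs trans to the C5 side chain; the epoxide configuration does not matter because both epoxide carbons lose it in steps 6 and 7.

Step 6
Reactants: 7 epoxy ketone
Product: 8 transposed allylic alcohol
Conditions: N2H4·H2O, AcOH (cat.), MeOH, 0 °C → rt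
Reagents that add atoms: none
Why: Wharton transposition (hydrazone, epoxide opening, loss of N2) moves the oxygen from C1 to C3 and the alkene to C1=C2, so the former α′-oxygen becomes the γ-oxygen (elemane O6) with its configuration intact.

Step 7
Reactants: 8 transposed allylic alcohol
Product: 9 transposed enone
Conditions: MnO2, CH2Cl2, rt
Reagents that add atoms: none
Why: MnO2 oxidation of the secondary allylic alcohol gives the enone whose only α′ position is the C8 methylene.

Step 8
Reactants: 9 transposed enone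
Product: 11 6β,8β-bis-silyloxy enone, via triethylsilyl dienol ether 10 (not isolated)
Conditions: LiN(iPr)2, Et3SiCl, THF, −78 °C; then mCPBA, NaHCO3, CH2Cl2/hexane, −20 °C
Reagents that add atoms: triethylsilyl chloride, CC[Si](Cl)(CC)CC; mCPBA, OOC(=O)c1cccc(Cl)c1
Why: Second Rubottom oxidation: kinetic enolisation is only possible at C8 and the peracid attacks anti to the C7 side chain, giving the all-trans 6,7,8 array whose three equatorial substituents lock the half-chair.

Step 9 (key step)
Reactants: 11 6β,8β-bis-silyloxy enone; 12 2-bromo-3,3-diethoxyprop-1-ene; 13 acetaldehyde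
Product: 15 aldol adduct, via metal enolate 14 (not isolated)
Conditions: 12, t-BuLi (2 equiv), Et2O, −78 °C; CuBr·SMe2 (0.5 equiv per Li); 11, −78 → −40 °C; ZnCl2 (THF), then 13, −78 °C; aq. NH4Cl
Reagents that add atoms: none
Why: Conjugate addition–aldol sequence: the alkenylcuprate adds axially to C5 of the locked enone anti to the C7 side chain (as in carvone), and the regiodefined enolate 14 is captured by acetaldehyde in an intermolecular aldol reaction on the face opposite the new axial C5 group, setting the quaternary C10 (CH3 β, two-carbon unit α; the carbinol epimers converge in step 10).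

Step 10
Reactants: 15 aldol adduct
Product: 16 vinyl ketone
Conditions: Ph2S[OC(CF3)2Ph]2 (Martin sulfurane), CH2Cl2, 0 °C → rt
Reagents that add atoms: none
Why: Martin sulfurane dehydration is an E2 elimination from the alkoxysulfonium intermediate and can only give the terminal vinyl group because C10 is quaternary.

Step 11
Reactants: 16 vinyl ketone
Product: 17 9β-alcohol
Conditions: LiBH(sBu)3 (L-Selectride), THF, −78 °C; aq. NH4Cl
Reagents that add atoms: none
Why: Substrate-controlled ketone reduction: the bulky hydride comes in equatorially because the axial path is blocked by the syn-axial C5 side chain, giving the axial 9β-alcohol cis to the 8β-silyloxy group.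

Step 12
Reactants: 17 9β-alcohol
Product: 18 9β-methacrylate
Conditions: methacrylic anhydride, Et3N, DMAP, BHT (trace), CH2Cl2, rt → 40 °C
Reagents that add atoms: methacrylic anhydride, CC(=C)C(=O)OC(=O)C(C)=C
Why: DMAP-catalysed acyl transfer esterifies the only free hydroxyl with retention at C9.

Step 13
Reactants: 18 9β-methacrylate
Product: 19 8β-alcohol
Conditions: PPTS (cat.), EtOH, 0 °C → rt
Reagents that add atoms: none
Why: Acid-catalysed ethanolysis removes the triethylsilyl ether much faster than the primary and the hindered secondary tert-butyldimethylsilyl ethers, and ethanol makes acetal exchange at C15 degenerate.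

Step 14
Reactants: 19 8β-alcohol
Product: 20 8β-mesylate
Conditions: MeSO2Cl, Et3N, CH2Cl2, −20 → 0 °C
Reagents that add atoms: methanesulfonyl chloride, CS(=O)(=O)Cl
Why: Sulfonylation turns the equatorial 8β-hydroxyl into a leaving group with retention, and the low temperature suppresses 1,2-acyl migration from O9.

Step 15
Reactants: 20 8β-mesylate
Product: 21 primary allylic alcohol
Conditions: HF·pyridine, pyridine, THF, 0 °C → rt
Reagents that add atoms: none
Why: Buffered fluoride desilylation cleaves the unhindered primary silyl ether selectively, the 6β-silyl ether being shielded by its two branched neighbours.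

Step 16
Reactants: 21 primary allylic alcohol
Product: 23 acrylic acid, via enal 22 (not isolated)
Conditions: MnO2, CH2Cl2, rt; filter; then NaClO2, NaH2PO4/Na2HPO4 (pH about 6.5), 2-methylbut-2-ene, t-BuOH/H2O, 0 °C → rt
Reagents that add atoms: sodium chlorite NaClO2, [Na+].[O-]Cl=O
Why: MnO2 oxidises the primary allylic alcohol to the enal and a near-neutral Pinnick oxidation takes it to the acrylic acid without hydrolysing the acetal or touching the alkenes.

Step 17
Reactants: 23 acrylic acid
Product: 24 cis-fused 8α,12-lactone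
Conditions: Cs2CO3, DMF, rt → 50 °C
Reagents that add atoms: none
Why: Intramolecular SN2 displacement of the 8β-mesylate by the carboxylate (5-exo-tet lactonisation) inverts C8 and so gives the cis-fused lactone with O8 α, trans to the 9β-ester.

Step 18
Reactants: 24 cis-fused 8α,12-lactone
Product: 25 6β-alcohol
Conditions: Bu4NF, AcOH (1:1), THF, 0 °C → rt
Reagents that add atoms: none
Why: Acetic-acid-buffered fluoride desilylation frees the 6β-hydroxyl without acid (which could close a cyclic acetal onto C15) and without strong base (which would attack the acrylate units).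

Step 19
Reactants: 25 6β-alcohol
Product: 26 6β-angelate acetal
Conditions: angelic acid, 2,4,6-trichlorobenzoyl chloride, Et3N, toluene, rt; then 25, BHT (trace), 80 °C (no DMAP)
Reagents that add atoms: angelic acid, C/C=C(/C)C(O)=O
Why: Yamaguchi-type esterification through the mixed anhydride, run without DMAP, acylates the hindered alcohol with retention at C6 and keeps the Z geometry of the angelate.

Step 20
Reactants: 26 6β-angelate acetal
Product: 27 CNP0102441.1
Conditions: PPTS (cat.), acetone/H2O (10:1), 40 °C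
Reagents that add atoms: water, O
Why: Mild acid-catalysed acetal hydrolysis unmasks the 2-substituted acrolein while the esters, the lactone and all stereocentres stay as they are.

**Compound list**

1 | (S)-(+)-carvone, (5S)-2-methyl-5-(prop-1-en-2-yl)cyclohex-2-en-1-one | CC1=CC[C@@H](CC1=O)C(C)=C | starting material
2 | (5S)-5-(3-chloroprop-1-en-2-yl)-2-methylcyclohex-2-en-1-one (10-chlorocarvone) | CC1=CC[C@@H](CC1=O)C(=C)CCl | intermediate
3 | (5S)-5-(3-acetoxyprop-1-en-2-yl)-2-methylcyclohex-2-en-1-one (10-acetoxycarvone) | CC1=CC[C@@H](CC1=O)C(=C)COC(C)=O | intermediate (not isolated)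
4 | (5S)-5-(3-hydroxyprop-1-en-2-yl)-2-methylcyclohex-2-en-1-one (10-hydroxycarvone) | CC1=CC[C@@H](CC1=O)C(=C)CO | intermediate
5 | (5S)-1-(tert-butyldimethylsilyloxy)-5-[3-(tert-butyldimethylsilyloxy)prop-1-en-2-yl]-2-methylcyclohexa-1(6),2-diene | CC1=CC[C@@H](C=C1O[Si](C)(C)C(C)(C)C)C(=C)CO[Si](C)(C)C(C)(C)C | intermediate
6 | 5,6-trans-6-(tert-butyldimethylsilyloxy)-5-[3-(tert-butyldimethylsilyloxy)prop-1-en-2-yl]-2-methylcyclohex-2-en-1-one | CC1=CC[C@@H]([C@@H](O[Si](C)(C)C(C)(C)C)C1=O)C(=C)CO[Si](C)(C)C(C)(C)C | intermediate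
7 | 2,3-epoxide of 6, epoxide oxygen trans to the C5 side chain (2,3-epoxy-2-methylcyclohexan-1-one with 6-OTBS and 5-side chain as in 6) | O=C1[C@H](O[Si](C)(C)C(C)(C)C)[C@@H](C(=C)CO[Si](C)(C)C(C)(C)C)C[C@@H]2O[C@]12C | intermediate
8 | 4,5-trans-1,4-cis-4-(tert-butyldimethylsilyloxy)-5-[3-(tert-butyldimethylsilyloxy)prop-1-en-2-yl]-2-methylcyclohex-2-en-1-ol (elemane positions: 9β-OH, 6β-OTBS, 7α side chain, C5=C10) | CC1=C[C@H](O[Si](C)(C)C(C)(C)C)[C@@H](C(=C)CO[Si](C)(C)C(C)(C)C)C[C@@H]1O | intermediate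
9 | 4,5-trans-4-(tert-butyldimethylsilyloxy)-5-[3-(tert-butyldimethylsilyloxy)prop-1-en-2-yl]-2-methylcyclohex-2-en-1-one (C9 ketone, 6β-OTBS, 7α side chain) | CC1=C[C@H](O[Si](C)(C)C(C)(C)C)[C@@H](C(=C)CO[Si](C)(C)C(C)(C)C)CC1=O | intermediate
10 | triethylsilyl dienol ether of 9 (C8=C9–OSiEt3, C10=C5) | CC1=C[C@H](O[Si](C)(C)C(C)(C)C)[C@@H](C(=C)CO[Si](C)(C)C(C)(C)C)C=C1O[Si](CC)(CC)CC | intermediate (not isolated)
11 | 4,5-trans-5,6-trans-4-(tert-butyldimethylsilyloxy)-6-(triethylsilyloxy)-5-[3-(tert-butyldimethylsilyloxy)prop-1-en-2-yl]-2-methylcyclohex-2-en-1-one (6β-OTBS, 7α side chain, 8β-OTES) | CC1=C[C@H](O[Si](C)(C)C(C)(C)C)[C@@H](C(=C)CO[Si](C)(C)C(C)(C)C)[C@H](O[Si](CC)(CC)CC)C1=O | intermediate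
12 | 2-bromo-3,3-diethoxyprop-1-ene (2-bromoacrolein diethyl acetal) | C=C(Br)C(OCC)OCC | starting material
13 | acetaldehyde | CC=O | starting material
14 | C9(O)=C10 metal enolate after 1,4-addition, drawn as the lithium enolate (5β-(3,3-diethoxyprop-1-en-2-yl), 6β-OTBS, 7α side chain, 8β-OTES) | [Li+].[O-]C1=C(C)[C@H](C(=C)C(OCC)OCC)[C@H](O[Si](C)(C)C(C)(C)C)[C@@H](C(=C)CO[Si](C)(C)C(C)(C)C)[C@@H]1O[Si](CC)(CC)CC | intermediate (not isolated)
15 | aldol adduct: C9 ketone with 10β-CH3, 10α-(1-hydroxyethyl) (both carbinol epimers), 5β-(3,3-diethoxyprop-1-en-2-yl), 6β-OTBS, 7α-[3-(TBSO)prop-1-en-2-yl], 8β-OTES | CC(O)[C@@]1(C)[C@H](C(=C)C(OCC)OCC)[C@H](O[Si](C)(C)C(C)(C)C)[C@@H](C(=C)CO[Si](C)(C)C(C)(C)C)[C@H](O[Si](CC)(CC)CC)C1=O | intermediate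
16 | vinyl ketone: as 15 but 10α-vinyl | C=C[C@@]1(C)[C@H](C(=C)C(OCC)OCC)[C@H](O[Si](C)(C)C(C)(C)C)[C@@H](C(=C)CO[Si](C)(C)C(C)(C)C)[C@H](O[Si](CC)(CC)CC)C1=O | intermediate
17 | 9β-alcohol of 16 (8β-OTES and 9β-OH cis) | C=C[C@@]1(C)[C@H](C(=C)C(OCC)OCC)[C@H](O[Si](C)(C)C(C)(C)C)[C@@H](C(=C)CO[Si](C)(C)C(C)(C)C)[C@H](O[Si](CC)(CC)CC)[C@@H]1O | intermediate
18 | 9β-methacrylate of 17 | C=C[C@@]1(C)[C@H](C(=C)C(OCC)OCC)[C@H](O[Si](C)(C)C(C)(C)C)[C@@H](C(=C)CO[Si](C)(C)C(C)(C)C)[C@H](O[Si](CC)(CC)CC)[C@@H]1OC(=O)C(C)=C | intermediate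
19 | 8β-alcohol (9β-methacrylate, 6β-OTBS, C12-OTBS) | C=C[C@@]1(C)[C@H](C(=C)C(OCC)OCC)[C@H](O[Si](C)(C)C(C)(C)C)[C@@H](C(=C)CO[Si](C)(C)C(C)(C)C)[C@H](O)[C@@H]1OC(=O)C(C)=C | intermediate
20 | 8β-methanesulfonate of 19 | C=C[C@@]1(C)[C@H](C(=C)C(OCC)OCC)[C@H](O[Si](C)(C)C(C)(C)C)[C@@H](C(=C)CO[Si](C)(C)C(C)(C)C)[C@H](OS(C)(=O)=O)[C@@H]1OC(=O)C(C)=C | intermediate
21 | C12 primary allylic alcohol (8β-OMs, 9β-methacrylate, 6β-OTBS) | C=C[C@@]1(C)[C@H](C(=C)C(OCC)OCC)[C@H](O[Si](C)(C)C(C)(C)C)[C@@H](C(=C)CO)[C@H](OS(C)(=O)=O)[C@@H]1OC(=O)C(C)=C | intermediate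
22 | C12 enal of 21 | C=C[C@@]1(C)[C@H](C(=C)C(OCC)OCC)[C@H](O[Si](C)(C)C(C)(C)C)[C@@H](C(=C)C=O)[C@H](OS(C)(=O)=O)[C@@H]1OC(=O)C(C)=C | intermediate (not isolated)
23 | C12 acrylic acid of 21 | C=C[C@@]1(C)[C@H](C(=C)C(OCC)OCC)[C@H](O[Si](C)(C)C(C)(C)C)[C@@H](C(=C)C(O)=O)[C@H](OS(C)(=O)=O)[C@@H]1OC(=O)C(C)=C | intermediate
24 | cis-fused 8α,12-lactone (α-methylene-γ-butyrolactone; 6β-OTBS, 9β-methacrylate, C15 diethyl acetal) | C=C[C@@]1(C)[C@H](C(=C)C(OCC)OCC)[C@H](O[Si](C)(C)C(C)(C)C)[C@H]2C(=C)C(=O)O[C@H]2[C@@H]1OC(=O)C(C)=C | intermediate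
25 | 6β-alcohol of 24 | C=C[C@@]1(C)[C@H](C(=C)C(OCC)OCC)[C@H](O)[C@H]2C(=C)C(=O)O[C@H]2[C@@H]1OC(=O)C(C)=C | intermediate
26 | 6β-angelate of 25 (C15 diethyl acetal of the target) | C=C[C@@]1(C)[C@H](C(=C)C(OCC)OCC)[C@H](OC(=O)/C(C)=C\C)[C@H]2C(=C)C(=O)O[C@H]2[C@@H]1OC(=O)C(C)=C | intermediate
27 | CNP0102441.1: (5R,6S,7R,8R,9R,10S; elemane numbering) 6β-angeloyloxy-9β-methacryloyloxy-15-oxoelema-1,3,11(13)-trien-12,8α-olide | C=C[C@@]1(C)[C@H](C(=C)C=O)[C@H](OC(=O)/C(C)=C\C)[C@H]2C(=C)C(=O)O[C@H]2[C@@H]1OC(=O)C(=C)C | target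

**Step count and risks**

Total step count: 20. Longest linear sequence: 20 steps (1 → 27); 12 and 13 are bought.

The three steps most likely to fail:

Step 9. The hindered tetrasubstituted enolate may give a poor aldol (proton transfer, retro-aldol), and the facial preference at C5 rests on the conformational lock. Fallback: set out from 11 and add the same cuprate in the presence of Me3SiCl to isolate the trimethylsilyl enol ether F1. MeLi regenerates the lithium enolate, which undergoes Michael addition to phenyl vinyl sulfoxide (a vinyl cation equivalent) to give the 2-(phenylsulfinyl)ethyl ketone F2. Thermolysis (toluene, 110 °C, CaCO3) expels PhSOH and gives the vinyl ketone 16 directly, so the route is rejoined at 16 and 15 is bypassed.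

Step 17. E2 elimination of the mesylate may compete with the inverting lactonisation. Fallback: set out from alcohol 19 and invert C8 by a Mitsunobu reaction with chloroacetic acid (PPh3, DIAD) to give the 8α-chloroacetate F3. Thiourea (NaHCO3, EtOH, 50 °C) removes the chloroacetyl group selectively to give the 8α-alcohol F4, and HF·pyridine frees the primary alcohol to give the 8α,12-diol F5. MnO2 then oxidises the allylic alcohol through the lactol to the lactone (oxidative lactonisation, no inversion needed), rejoining the route at 24.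

Step 19. The hindered 6β-alcohol may react slowly, and any isomerisation would give the tiglate. Fallback: set out from 25 and build the Z-alkene on the oxygen instead. DCC/DMAP coupling with 2-[bis(2,2,2-trifluoroethoxy)phosphoryl]propanoic acid gives the phosphonopropanoate ester F6. Still–Gennari olefination (KN(SiMe3)2, 18-crown-6, acetaldehyde 13, THF, −78 °C) forms the Z-trisubstituted enoate, rejoining the route at 26.

**Further compounds**

F1 | step 9 | trimethylsilyl enol ether of the 1,4-adduct (C9(OSiMe3)=C10; 5β-(3,3-diethoxyprop-1-en-2-yl), 6β-OTBS, 7α side chain, 8β-OTES) | C[Si](C)(C)OC1=C(C)[C@H](C(=C)C(OCC)OCC)[C@H](O[Si](C)(C)C(C)(C)C)[C@@H](C(=C)CO[Si](C)(C)C(C)(C)C)[C@@H]1O[Si](CC)(CC)CC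
F2 | step 9 | 10α-[2-(phenylsulfinyl)ethyl] ketone (as 16 with CH2CH2S(O)Ph in place of vinyl; sulfoxide epimers) | O=S(CC[C@@]1(C)[C@H](C(=C)C(OCC)OCC)[C@H](O[Si](C)(C)C(C)(C)C)[C@@H](C(=C)CO[Si](C)(C)C(C)(C)C)[C@H](O[Si](CC)(CC)CC)C1=O)c1ccccc1
F3 | step 17 | 8α-chloroacetate (C8 epimer series of 19) | C=C[C@@]1(C)[C@H](C(=C)C(OCC)OCC)[C@H](O[Si](C)(C)C(C)(C)C)[C@@H](C(=C)CO[Si](C)(C)C(C)(C)C)[C@@H](OC(=O)CCl)[C@@H]1OC(=O)C(C)=C
F4 | step 17 | 8α-alcohol (C8 epimer of 19) | C=C[C@@]1(C)[C@H](C(=C)C(OCC)OCC)[C@H](O[Si](C)(C)C(C)(C)C)[C@@H](C(=C)CO[Si](C)(C)C(C)(C)C)[C@@H](O)[C@@H]1OC(=O)C(C)=C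
F5 | step 17 | 8α,12-diol | C=C[C@@]1(C)[C@H](C(=C)C(OCC)OCC)[C@H](O[Si](C)(C)C(C)(C)C)[C@@H](C(=C)CO)[C@@H](O)[C@@H]1OC(=O)C(C)=C
F6 | step 19 | 6β-{2-[bis(2,2,2-trifluoroethoxy)phosphoryl]propanoate} of 25 (epimers at the phosphonate carbon) | C=C[C@@]1(C)[C@H](C(=C)C(OCC)OCC)[C@H](OC(=O)C(C)P(=O)(OCC(F)(F)F)OCC(F)(F)F)[C@H]2C(=C)C(=O)O[C@H]2[C@@H]1OC(=O)C(C)=C
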